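**Retrosynthetic overview**
1. Target 34 ⇐ bis-silyl ether 33 (desilylation) ⇐ β-keto lactone 31 (α-methylenation at C16).
2. Key disconnection (C8–C15 and C8–C14): ring D (C8, C14, C13, C16, C15) is cut back to a 3-substituted cyclobutanone (C15, C14, C13, C16). This is ring-expanded by one carbon, the α-diazo lactone carbon C8 of 29, in a strain-releasing formal C–C insertion that closes ring C (C8, C9, C11, C12, C13, C14) in the same operation.
3. Enabling feature: C8 is both the α-carbon of the C7 lactone (ring C10–C20–O–C7–C8–C9) and the quaternary neighbour of the C15 ketone of ring D, and C13 carries two CH2 groups (C14, C16). The four-membered precursor is therefore symmetrical and either CH2 can migrate.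
4. 29 ⇐ unsaturated spirolactone 16 + nitroalkane 22 (C9–C11 by conjugate addition/Nef, C11–O by Felkin–Anh hydrosilylation); 16 ⇐ spiro-epoxide 13 + acrylate (C10 by radical spirolactonisation) ⇐ 4,4-dimethylcyclohexane-1,3-dione 1 (C5 by copper hydride reduction, C1 by Luche reduction).
5. Order of ring formation: ring A (present in 1) → lactone ring (step 8) → cyclobutane (brought in with 22) → rings C and D together (step 17).

Key step: step 17

Remarks on the chemistry:
- Locants C1–C20 are those of the ent-kaurane skeleton of the target (C1 acetoxy carbon, C4 CMe2, C5–C6 CH–CH2O, C7 lactone C=O, C8, C9, C10 spiro carbon, C11 carbinol, C13 bridgehead CH, C14 bridge CH2, C15 ketone, C16=C17, C20 lactone OCH2).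
- Assumption: (R)-DTBM-SEGPHOS is taken to deliver hydride to the enone face that gives 5R in step 4; if the sense is opposite, the (S)-ligand is used.
- Centres that are formed as mixtures and later destroyed are written without a stereo mark.

Step 1
Reactants: 1 4,4-dimethylcyclohexane-1,3-dione
Product: 2 6,6-dimethyl-3-(2-methylpropoxy)cyclohex-2-en-1-one
Conditions: i-BuOH, TsOH·H2O (cat.), toluene, reflux (Dean–Stark)
Reagents that add atoms: 2-methylpropan-1-ol, CC(C)CO
Why: Acid-catalysed vinylogous esterification takes place at the carbonyl remote from the gem-dimethyl group, which leaves the hindered C=O (future C5) free for 1,2-addition.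

Step 2
Reactants: 2 vinylogous ester
Product: 5 3-(hydroxymethyl)-4,4-dimethylcyclohex-2-en-1-one, via β-hydroxysilane 3 (not isolated), via diol 4 (not isolated)
Conditions: (i-PrO)Me2SiCH2MgCl [from (i-PrO)Me2SiCH2Cl, Mg], THF, 0 °C; then KF, KHCO3, 30% H2O2, THF/MeOH, rt; then 1 M HCl, THF, rt
Reagents that add atoms: [dimethyl(propan-2-yloxy)silyl]methylmagnesium chloride, CC(C)O[Si](C)(C)C[Mg]Cl; hydrogen peroxide, OO
Why: Stork–Danheiser sequence: 1,2-addition of the hydroxymethyl-anion equivalent, Tamao oxidation of the C–Si bond and acid-induced 1,3-carbonyl transposition should give the β-(hydroxymethyl) enone; no stereocentre survives.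

Step 3
Reactants: 5 hydroxymethyl enone
Product: 6 3-({[tert-butyl(diphenyl)silyl]oxy}methyl)-4,4-dimethylcyclohex-2-en-1-one
Conditions: TBDPSCl, imidazole, DMF, rt
Reagents that add atoms: tert-butyl(chloro)diphenylsilane, CC(C)(C)[Si](Cl)(c1ccccc1)c1ccccc1
Why: Standard silylation of the primary alcohol installs the C6–O protecting group that is kept to the last step.

Step 4
Reactants: 6 silyloxymethyl enone
Product: 10 (3R)-3-({[tert-butyl(diphenyl)silyl]oxy}methyl)-4,4-dimethyl-2-methylidenecyclohexan-1-one, via enol silane 7 (not isolated), via Mannich base 8 (not isolated), via ammonium iodide 9 (not isolated)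
Conditions: Cu(OAc)2 (3 mol %), (R)-DTBM-SEGPHOS (3 mol %), (MeO)2MeSiH, toluene, 0 °C → rt; then CH2=NMe2+ I−, CH2Cl2, rt; then MeI; then aq. NaHCO3
Reagents that add atoms: N,N-dimethylmethylideneammonium iodide (Eschenmoser's salt), C=[N+](C)C.[I-]
Why: Copper hydride-catalysed asymmetric 1,4-reduction of the β,β-disubstituted enone sets C5 under ligand control and gives the enol silane regiospecifically toward C10, which is aminomethylated (Mukaiyama–Mannich reaction) and eliminated (Hofmann-type) to the exocyclic enone.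

Step 5
Reactants: 10 methylidene ketone
Product: 11 (1S,3R)-3-({[tert-butyl(diphenyl)silyl]oxy}methyl)-4,4-dimethyl-2-methylidenecyclohexan-1-ol
Conditions: NaBH4, CeCl3·7H2O, MeOH, −78 °C
Reagents that add atoms: none
Why: Luche 1,2-reduction; axial hydride attack on the chair with the C5 substituent equatorial (or attack anti to that substituent when it is axial) should place the C1 oxygen cis to the C5 CH2O group.

Step 6
Reactants: 11 allylic alcohol
Product: 12 triethylsilyl ether of 11
Conditions: Et3SiCl, imidazole, DMF, rt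
Reagents that add atoms: chlorotriethylsilane, CC[Si](Cl)(CC)CC
Why: Silylation masks the C1 hydroxyl so that only the C20 oxygen can lactonise in step 8; the triethylsilyl group is chosen because it is removed together with the ketal in step 15.

Step 7
Reactants: 12 silyl ether
Product: 13 spiro-epoxide of 12 (both epimers at C10)
Conditions: mCPBA, NaHCO3, CH2Cl2, 0 °C
Reagents that add atoms: 3-chloroperbenzoic acid, OOC(=O)c1cccc(Cl)c1
Why: Prilezhaev epoxidation of the only alkene; face selectivity is irrelevant because both epimers converge on the same planar C10 radical in step 8.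

Step 8
Reactants: 13 spiro-epoxide
Product: 14 (6S,7S,11R)-11-({[tert-butyl(diphenyl)silyl]oxy}methyl)-10,10-dimethyl-7-[(triethylsilyl)oxy]-2-oxaspiro[5.5]undecan-3-one
Conditions: Cp2TiCl2 (20 mol %), Zn dust, 2,4,6-collidine·HCl, CF3CH2O2CCH=CH2, THF, rt
Reagents that add atoms: 2,2,2-trifluoroethyl prop-2-enoate, C=CC(=O)OCC(F)(F)F
Why: Homolytic epoxide opening by trivalent titanium gives the tertiary C10 radical, whose Giese addition to the acrylate should occur anti to the axial C4 methyl group and to the flanking C1 and C5 substituents (C9 arm trans to O1 and C6); the C20 titanium alkoxide then closes the δ-lactone on the activated ester.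

Step 9
Reactants: 14 spirolactone
Product: 16 (6S,7S,11R)-11-({[tert-butyl(diphenyl)silyl]oxy}methyl)-10,10-dimethyl-7-[(triethylsilyl)oxy]-2-oxaspiro[5.5]undec-4-en-3-one, via α-selanyl lactone 15 (not isolated)
Conditions: LiN(i-Pr)2, THF, −78 °C; PhSeBr; then 30% H2O2, pyridine, CH2Cl2, 0 °C → rt
Reagents that add atoms: none
Why: α-Selenenylation of the lactone enolate followed by oxidation at selenium and syn-elimination toward C9 (the only β-hydrogens) should give the α,β-unsaturated δ-lactone.

Step 10
Reactants: 17 methyl 3,3-dimethoxycyclobutane-1-carboxylate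
Product: 18 3,3-dimethoxycyclobutane-1-carbaldehyde
Conditions: i-Bu2AlH, CH2Cl2, −78 °C
Reagents that add atoms: none
Why: Partial reduction of the ester stops at the aldehyde because the tetrahedral aluminate is stable at low temperature.

Step 11
Reactants: 18 aldehyde
Product: 21 1,1-dimethoxy-3-[(E)-2-nitroethenyl]cyclobutane, via nitro alcohol 19 (not isolated), via nitro mesylate 20 (not isolated)
Conditions: MeNO2, KOt-Bu (cat.), THF/t-BuOH, 0 °C; then MsCl, Et3N, CH2Cl2, −20 → 0 °C
Reagents that add atoms: nitromethane, C[N+](=O)[O-]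
Why: Henry reaction followed by E1cB elimination of the β-nitro mesylate gives the conjugated (E)-nitroalkene.

Step 12
Reactants: 21 nitroalkene
Product: 22 1,1-dimethoxy-3-(2-nitroethyl)cyclobutane
Conditions: NaBH4, EtOH/THF, 0 °C
Reagents that add atoms: none
Why: Conjugate hydride reduction of the nitroalkene gives the primary nitroalkane that carries C11–C16.

Step 13
Reactants: 16 unsaturated spirolactone; 22 nitroalkane
Product: 24 keto lactone (14 carrying at C9 a 2-(3,3-dimethoxycyclobutyl)acetyl group on the C1 face), via nitro adduct 23 (not isolated)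
Conditions: 22 (2 equiv), DBU, MeCN, rt; then 60 °C
Reagents that add atoms: none
Why: Amidine-mediated conjugate addition of the nitronate to C9 and base-promoted Nef reaction of the secondary nitro group give the 1,4-keto lactone; both the addition and the reversible equilibration at C9 should favour the C1 face, which is flanked only by an oxygen substituent, over the C5 face with its CH2OSi group next to the gem-dimethyl carbon, and the C11 nitro epimers converge on the ketone.

Step 14
Reactants: 24 keto lactone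
Product: 25 C11 tert-butyldimethylsilyl ether (C11 configured as in the target)
Conditions: CuCl (5 mol %), NaOt-Bu (5 mol %), 1,2-bis(diphenylphosphino)benzene (5 mol %), t-BuMe2SiH, toluene, rt
Reagents that add atoms: tert-butyl(dimethyl)silane, CC(C)(C)[SiH](C)C
Why: Copper hydride-catalysed hydrosilylation of the dialkyl ketone should follow Felkin–Anh control (quaternary C10 as the large group anti to the hydride) and gives the silyl ether directly, so no free γ-alkoxide is formed that could translactonise.

Step 15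
Reactants: 25 silyl ether
Product: 28 α-diazo lactone with free C1 hydroxyl and free cyclobutanone, via trifluoroacetyl lactone 26 (not isolated), via trifluoroacetyl keto alcohol 27 (not isolated)
Conditions: LiN(SiMe3)2, THF, −78 °C; CF3CO2CH2CF3; then 1 M HCl, THF, 0 °C → rt; then MsN3, Et3N, H2O, MeCN, rt
Reagents that add atoms: methanesulfonyl azide, CS(=O)(=O)N=[N+]=[N-]
Why: Detrifluoroacetylative (Regitz-type) diazo transfer: the lactone is the only enolisable carbonyl while the ketone is masked, mild acid then frees the cyclobutanone and the C1 alcohol, and the activated β-dicarbonyl accepts the diazo group under amine base that the cyclobutanone tolerates.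

Step 16
Reactants: 28 diazo alcohol
Product: 29 C1 acetate of 28
Conditions: Ac2O, Et3N, DMAP (cat.), CH2Cl2, 0 °C → rt
Reagents that add atoms: acetic anhydride, CC(=O)OC(C)=O
Why: DMAP-catalysed acetylation of the only free hydroxyl; the acceptor-substituted diazo group and the cyclobutanone are inert under these conditions.

Step 17
Reactants: 29 diazo lactone acetate
Product: 31 17-nor-maoyecrystal E 6-O-TBDPS 11-O-TBS bis-silyl ether (C16 = CH2), via diazonium betaine 30 (not isolated)
Conditions: BF3·OEt2 (0.3 equiv), CH2Cl2 (0.005 M), −78 → −30 °C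
Reagents that add atoms: none
Why: Proposed new method: BF3 activates the strained cyclobutanone C15=O, the nucleophilic diazo carbon C8 adds to it to give betaine 30, and the cyclobutane CH2 antiperiplanar to the C8–N2+ bond (it becomes C14) migrates from C15 to C8 with loss of N2 and inversion at C8, which regenerates C15=O as the ring-D cyclopentanone; the closest known reaction type is the Lewis-acid-catalysed Tiffeneau–Demjanov-type ring expansion of cyclobutanones and other cycloalkanones with α-alkyl-α-diazo esters, run here intramolecularly to give a bridged product. The first bond (C8–C15) forms by a 7-exo-trig addition to the carbonyl across the 1,3-positions of the cyclobutane, ring C is closed by the 1,2-shift that forms C8–C14, and ring D arises from the four-membered ring by one-carbon expansion driven by release of ring strain. The new quaternary centre C8 is controlled by C9: the tether leaves C9 on the lactone face bearing C11, which stands pseudoaxial to avoid allylic strain with the C8=N2 unit, so C15 bonds to that face and, after inversion, C14 ends syn to C11 and C15 syn to H9. C13 is fixed by the bridge, because only the CH2 anti to N2+ can migrate, which desymmetrises the two equivalent α-carbons of the cyclobutanone. The step needs C-attack at the ketone and carbon migration instead of epoxide formation, 1,2-hydride shift from C9 or carbene chemistry; the strained ketone, the absence of a carbene-forming metal, low temperature and high dilution should secure this, and migration regiochemistry is not an issue because C14 and C16 are constitutionally equivalent.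

Step 18
Reactants: 31 β-keto lactone
Product: 33 maoyecrystal E 6-O-TBDPS 11-O-TBS bis-silyl ether, via Mannich base 32 (not isolated)
Conditions: (CH2O)n, PhNHMe·CF3CO2H, THF, 65 °C
Reagents that add atoms: paraformaldehyde (as formaldehyde), C=O
Why: Mannich-type α-methylenation through the enol; C15 can enolise only toward C16 because C8 is quaternary, and the Mannich base eliminates in the flask.

Step 19
Reactants: 33 bis-silyl ether
Product: 34 maoyecrystal E
Conditions: HF·pyridine, pyridine, THF, 0 °C → rt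
Reagents that add atoms: none
Why: Fluoride cleaves both silyl ethers; the acetate, the lactone and the exocyclic enone should tolerate buffered HF·pyridine, and the rigid skeleton keeps the C11 hydroxyl trans to C7 so that it cannot translactonise.

**Compound list**
1 | 4,4-dimethylcyclohexane-1,3-dione | O=C1CC(=O)C(C)(C)CC1 | starting material
2 | 6,6-dimethyl-3-(2-methylpropoxy)cyclohex-2-en-1-one | CC(C)COC1=CC(=O)C(C)(C)CC1 | intermediate
3 | 1-{[dimethyl(propan-2-yloxy)silyl]methyl}-6,6-dimethyl-3-(2-methylpropoxy)cyclohex-2-en-1-ol (racemic, magnesium alkoxide in the flask) | CC(C)COC1=CC(O)(C[Si](C)(C)OC(C)C)C(C)(C)CC1 | intermediate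
4 | 1-(hydroxymethyl)-6,6-dimethyl-3-(2-methylpropoxy)cyclohex-2-en-1-ol (racemic) | CC(C)COC1=CC(O)(CO)C(C)(C)CC1 | intermediate
5 | 3-(hydroxymethyl)-4,4-dimethylcyclohex-2-en-1-one | O=C1C=C(CO)C(C)(C)CC1 | intermediate
6 | 3-({[tert-butyl(diphenyl)silyl]oxy}methyl)-4,4-dimethylcyclohex-2-en-1-one | O=C1C=C(CO[Si](c2ccccc2)(c2ccccc2)C(C)(C)C)C(C)(C)CC1 | intermediate
7 | dimethoxy(methyl)silyl enol ether (C1=C10) of the C5-configured 3-(silyloxymethyl)-4,4-dimethylcyclohexanone | CO[Si](C)(OC)OC1=C[C@H](CO[Si](c2ccccc2)(c2ccccc2)C(C)(C)C)C(C)(C)CC1 | intermediate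
8 | 2-[(dimethylamino)methyl] Mannich base of that ketone (C10 epimers) | CN(C)CC1C(=O)CCC(C)(C)[C@H]1CO[Si](c1ccccc1)(c1ccccc1)C(C)(C)C | intermediate
9 | trimethylammonium iodide of 8 | C[N+](C)(C)CC1C(=O)CCC(C)(C)[C@H]1CO[Si](c1ccccc1)(c1ccccc1)C(C)(C)C.[I-] | intermediate
10 | (3R)-3-({[tert-butyl(diphenyl)silyl]oxy}methyl)-4,4-dimethyl-2-methylidenecyclohexan-1-one | C=C1C(=O)CCC(C)(C)[C@H]1CO[Si](c1ccccc1)(c1ccccc1)C(C)(C)C | intermediate
11 | (1S,3R)-3-({[tert-butyl(diphenyl)silyl]oxy}methyl)-4,4-dimethyl-2-methylidenecyclohexan-1-ol (OH cis to CH2OSi) | C=C1[C@@H](O)CCC(C)(C)[C@H]1CO[Si](c1ccccc1)(c1ccccc1)C(C)(C)C | intermediate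
12 | (1S,3R) triethylsilyl ether of 11 | C=C1[C@@H](O[Si](CC)(CC)CC)CCC(C)(C)[C@H]1CO[Si](c1ccccc1)(c1ccccc1)C(C)(C)C | intermediate
13 | 1-oxaspiro[2.5]octane spiro-epoxide of 12 (both epimers at the spiro carbon C10) | C1OC12[C@@H](O[Si](CC)(CC)CC)CCC(C)(C)[C@H]2CO[Si](c1ccccc1)(c1ccccc1)C(C)(C)C | intermediate
14 | (6S,7S,11R)-11-({[tert-butyl(diphenyl)silyl]oxy}methyl)-10,10-dimethyl-7-[(triethylsilyl)oxy]-2-oxaspiro[5.5]undecan-3-one (C20, O1 and C6 mutually cis on ring A) | O=C1CC[C@]2(CO1)[C@@H](O[Si](CC)(CC)CC)CCC(C)(C)[C@H]2CO[Si](c1ccccc1)(c1ccccc1)C(C)(C)C | intermediate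
15 | 4-(phenylselanyl) derivative of 14 (C8 epimers) | O=C1C([Se]c3ccccc3)C[C@]2(CO1)[C@@H](O[Si](CC)(CC)CC)CCC(C)(C)[C@H]2CO[Si](c1ccccc1)(c1ccccc1)C(C)(C)C | intermediate
16 | (6S,7S,11R)-11-({[tert-butyl(diphenyl)silyl]oxy}methyl)-10,10-dimethyl-7-[(triethylsilyl)oxy]-2-oxaspiro[5.5]undec-4-en-3-one | O=C1C=C[C@]2(CO1)[C@@H](O[Si](CC)(CC)CC)CCC(C)(C)[C@H]2CO[Si](c1ccccc1)(c1ccccc1)C(C)(C)C | intermediate
17 | methyl 3,3-dimethoxycyclobutane-1-carboxylate | COC(=O)C1CC(OC)(OC)C1 | starting material
18 | 3,3-dimethoxycyclobutane-1-carbaldehyde | O=CC1CC(OC)(OC)C1 | intermediate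
19 | 1-(3,3-dimethoxycyclobutyl)-2-nitroethan-1-ol (racemic) | OC(C[N+](=O)[O-])C1CC(OC)(OC)C1 | intermediate
20 | methanesulfonate of 19 | CS(=O)(=O)OC(C[N+](=O)[O-])C1CC(OC)(OC)C1 | intermediate
21 | 1,1-dimethoxy-3-[(E)-2-nitroethenyl]cyclobutane | [O-][N+](=O)/C=C/C1CC(OC)(OC)C1 | intermediate
22 | 1,1-dimethoxy-3-(2-nitroethyl)cyclobutane | [O-][N+](=O)CCC1CC(OC)(OC)C1 | intermediate
23 | nitro adduct: 14 carrying at C9 (C1 face) a 2-(3,3-dimethoxycyclobutyl)-1-nitroethyl group (C11 epimers) | O=C1C[C@@H](C(CC3CC(OC)(OC)C3)[N+](=O)[O-])[C@]2(CO1)[C@@H](O[Si](CC)(CC)CC)CCC(C)(C)[C@H]2CO[Si](c1ccccc1)(c1ccccc1)C(C)(C)C | intermediate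
24 | keto lactone: 14 carrying at C9 (C1 face) a 2-(3,3-dimethoxycyclobutyl)acetyl group | O=C1C[C@@H](C(=O)CC3CC(OC)(OC)C3)[C@]2(CO1)[C@@H](O[Si](CC)(CC)CC)CCC(C)(C)[C@H]2CO[Si](c1ccccc1)(c1ccccc1)C(C)(C)C | intermediate
25 | C11 tert-butyldimethylsilyl ether: 14 carrying at C9 a 1-silyloxy-2-(3,3-dimethoxycyclobutyl)ethyl group, C9 and C11 configured as in the target | O=C1C[C@@H]([C@@H](O[Si](C)(C)C(C)(C)C)CC3CC(OC)(OC)C3)[C@]2(CO1)[C@@H](O[Si](CC)(CC)CC)CCC(C)(C)[C@H]2CO[Si](c1ccccc1)(c1ccccc1)C(C)(C)C | intermediate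
26 | C8-trifluoroacetyl derivative of 25 (C8 epimers/enol) | O=C1C(C(=O)C(F)(F)F)[C@@H]([C@@H](O[Si](C)(C)C(C)(C)C)CC3CC(OC)(OC)C3)[C@]2(CO1)[C@@H](O[Si](CC)(CC)CC)CCC(C)(C)[C@H]2CO[Si](c1ccccc1)(c1ccccc1)C(C)(C)C | intermediate
27 | C8-trifluoroacetyl lactone with free cyclobutanone and free C1 hydroxyl | O=C1C(C(=O)C(F)(F)F)[C@@H]([C@@H](O[Si](C)(C)C(C)(C)C)CC3CC(=O)C3)[C@]2(CO1)[C@@H](O)CCC(C)(C)[C@H]2CO[Si](c1ccccc1)(c1ccccc1)C(C)(C)C | intermediate
28 | C8-diazo spirolactone with 3-oxocyclobutyl side chain, C11 OTBS, C6 OTBDPS, free C1 hydroxyl | O=C1C(=[N+]=[N-])[C@@H]([C@@H](O[Si](C)(C)C(C)(C)C)CC3CC(=O)C3)[C@]2(CO1)[C@@H](O)CCC(C)(C)[C@H]2CO[Si](c1ccccc1)(c1ccccc1)C(C)(C)C | intermediate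
29 | C1 acetate of 28 | O=C1C(=[N+]=[N-])[C@@H]([C@@H](O[Si](C)(C)C(C)(C)C)CC3CC(=O)C3)[C@]2(CO1)[C@@H](OC(C)=O)CCC(C)(C)[C@H]2CO[Si](c1ccccc1)(c1ccccc1)C(C)(C)C | intermediate
30 | bridged β-(trifluoroboranuidyloxy) diazonium betaine (C8–C15 bond formed; N2+ on C8 syn to H9; bicyclo[4.1.1] cyclobutane, bridging cis by necessity) | F[B-](F)(F)OC12CC(C1)C[C@H](O[Si](C)(C)C(C)(C)C)[C@H]3[C@]4(COC(=O)[C@@]23[N+]#N)[C@@H](OC(C)=O)CCC(C)(C)[C@H]4CO[Si](c5ccccc5)(c5ccccc5)C(C)(C)C | intermediate
31 | 17-nor-maoyecrystal E 6-O-TBDPS 11-O-TBS bis-silyl ether (C16 = CH2; all stereocentres as in the target) | C1C(=O)[C@]23C[C@H]1C[C@H](O[Si](C)(C)C(C)(C)C)[C@H]2[C@]1(COC3=O)[C@@H](OC(C)=O)CCC(C)(C)[C@H]1CO[Si](c1ccccc1)(c1ccccc1)C(C)(C)C | intermediate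
32 | C16 (N-methylanilino)methyl Mannich base of 31 (C16 epimers) | CN(c4ccccc4)CC1C(=O)[C@]23C[C@H]1C[C@H](O[Si](C)(C)C(C)(C)C)[C@H]2[C@]1(COC3=O)[C@@H](OC(C)=O)CCC(C)(C)[C@H]1CO[Si](c1ccccc1)(c1ccccc1)C(C)(C)C | intermediate
33 | maoyecrystal E 6-O-TBDPS 11-O-TBS bis-silyl ether | C=C1C(=O)[C@]23C[C@H]1C[C@H](O[Si](C)(C)C(C)(C)C)[C@H]2[C@]1(COC3=O)[C@@H](OC(C)=O)CCC(C)(C)[C@H]1CO[Si](c1ccccc1)(c1ccccc1)C(C)(C)C | intermediate
34 | maoyecrystal E (1S,5R,8S,9S,10R,11S,13S) | C=C1C(=O)[C@]23C[C@H]1C[C@H](O)[C@H]2[C@]1(COC3=O)[C@@H](OC(C)=O)CCC(C)(C)[C@H]1CO | target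

**Step count and risks**
Total step count: 19. Longest linear sequence: 16 (steps 1–9 and 13–19; the side-chain branch, steps 10–12, joins at step 13).

Steps most likely to fail:

1. Step 17 (proposed new method). What may go wrong: the diazo carbon fails to engage the tethered ketone (protonation or dimerisation of the diazo lactone, 1,2-hydride shift from C9), or it adds from the lactone face anti to the tether, which gives the C8/C13-epimeric bridge. Fallback with known chemistry, setting out from 29: PhSeCl adds across the diazo carbon with loss of N2 to give the α-chloro-α-(phenylselanyl) lactone F1. SmI2 (THF, −78 °C) then generates the α-selanyl enolate, which adds to the cyclobutanone in an intramolecular Reformatsky reaction to give the bridged β-hydroxy selenide F2. AgBF4-assisted seleno-pinacol-type ring expansion of this cyclobutanol (CH2 migration antiperiplanar to the departing PhSe group) returns to the route at 31.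

2. Step 13. What may go wrong: sluggish addition to the neopentyl β-carbon with retro-Michael reversal, insufficient face selectivity at C9, or an incomplete Nef stage. Fallback, setting out from 22 and 16: oxidative Nef reaction of the primary nitroalkane 22 (KOH, MeOH; then KMnO4, MgSO4, 0 °C) gives 2-(3,3-dimethoxycyclobutyl)acetaldehyde F3. Its acyl radical, generated by hydrogen-atom abstraction with the photocatalyst (n-Bu4N)4W10O32 under 365 nm light, adds irreversibly to the β-carbon of 16 (radical hydroacylation) and returns to the route at 24; the C9 epimers can then be equilibrated with DBU.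

3. Step 4. What may go wrong: slow hydride transfer to the fully substituted β-carbon next to the quaternary carbon, low enantioselectivity, or loss of regiochemical integrity of the enol silane before aminomethylation. Fallback, setting out from 2, which sets C5 by C–C instead of C–H bond formation: i-Bu2AlH reduction and acidic work-up (reductive carbonyl transposition) give 4,4-dimethylcyclohex-2-en-1-one F4. CuBr·SMe2/Josiphos-catalysed asymmetric conjugate addition of (i-PrO)Me2SiCH2MgCl, with trapping of the magnesium enolate by Eschenmoser's salt, gives Mannich base F5. Quaternisation with MeI gives ammonium iodide F6, and elimination gives methylidene ketone F7. Luche reduction gives allylic alcohol F8, Tamao oxidation gives diol F9, and selective silylation of the primary hydroxyl with TBDPSCl returns to the route at 11.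

Further compounds
F1 | step 17 | C8-chloro-C8-(phenylselanyl) lactone derived from 29 (C8 epimers) | O=C1C(Cl)([Se]c4ccccc4)[C@@H]([C@@H](O[Si](C)(C)C(C)(C)C)CC3CC(=O)C3)[C@]2(CO1)[C@@H](OC(C)=O)CCC(C)(C)[C@H]2CO[Si](c1ccccc1)(c1ccccc1)C(C)(C)C
F2 | step 17 | bridged β-hydroxy selenide (C8–C15 bond formed, PhSe on C8 syn to H9, bicyclo[4.1.1] cyclobutanol) | OC12CC(C1)C[C@H](O[Si](C)(C)C(C)(C)C)[C@H]3[C@]4(COC(=O)[C@@]23[Se]c5ccccc5)[C@@H](OC(C)=O)CCC(C)(C)[C@H]4CO[Si](c6ccccc6)(c6ccccc6)C(C)(C)C
F3 | step 13 | 2-(3,3-dimethoxycyclobutyl)acetaldehyde | O=CCC1CC(OC)(OC)C1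
F4 | step 4 | 4,4-dimethylcyclohex-2-en-1-one | CC1(C)C=CC(=O)CC1
F5 | step 4 | 2-[(dimethylamino)methyl]-3-{[dimethyl(propan-2-yloxy)silyl]methyl}-4,4-dimethylcyclohexan-1-one (C5 set, C10 epimers) | CN(C)CC1C(=O)CCC(C)(C)[C@H]1C[Si](C)(C)OC(C)C
F6 | step 4 | trimethylammonium iodide of F5 | C[N+](C)(C)CC1C(=O)CCC(C)(C)[C@H]1C[Si](C)(C)OC(C)C.[I-]
F7 | step 4 | (3R)-3-{[dimethyl(propan-2-yloxy)silyl]methyl}-4,4-dimethyl-2-methylidenecyclohexan-1-one | C=C1C(=O)CCC(C)(C)[C@H]1C[Si](C)(C)OC(C)C
F8 | step 4 | (1S,3R)-3-{[dimethyl(propan-2-yloxy)silyl]methyl}-4,4-dimethyl-2-methylidenecyclohexan-1-ol | C=C1[C@@H](O)CCC(C)(C)[C@H]1C[Si](C)(C)OC(C)C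
F9 | step 4 | (1S,3R)-3-(hydroxymethyl)-4,4-dimethyl-2-methylidenecyclohexan-1-ol | C=C1[C@@H](O)CCC(C)(C)[C@H]1CO
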